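**Plan**

- Retrosynthesis: the three O-methyl groups and the three acetals come off last. The cyclopentanone C1 oxygen is traced back to a C1=C2 alkene. Then both exocyclic bonds of the cyclopropane are cut at once: cyclopropane C3–CH2 (oxobutyl chain) and cyclopropane C1–C2 (cyclopentane).
- This leaves a ketal-protected 3-oxobutyl Grignard reagent, 3,3-dimethylcyclopropene and a 1-iodo-5-methylcyclopentene that already carries the benzylic arm. In the iodide, C–I goes back to a ketone, the two aryl CHO groups to a Rieche formylation, and the quaternary C–CH3 and benzylic C–CH2(isobutyl) bonds to a conjugate addition/enolate methylation on an arylidene cyclopentanone (aldol C=C).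
- Forward: the five-membered ring is bought and the three-membered ring is made as the cyclopropene. Steps 1–6 build the iodide, step 10 joins the three fragments, then oxygen goes onto C1, C2 is equilibrated and the masks are removed.
- Stereochemistry: the benzylic carbon comes from a chiral Cu catalyst, the quaternary carbon from allylic-strain-controlled methylation of the resulting enolate, both cyclopropane carbons from chiral-Cu syn-carbomagnesiation carried with retention through Zn and Pd, and cyclopentanone C2 from thermodynamic epimerisation.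
- Enabling feature: the cis-1,2-disubstituted 3,3-dimethylcyclopropane, whose two adjacent ring CH carbons carry the chain CH2 and cyclopentanone C2. This is what syn addition of carbon and metal across the C=C of the symmetric cyclopropene, followed by stereoretentive coupling, delivers.

Key step: step 10

Remark: Ar′ = 3,5-bis(1,3-dioxolan-2-yl)-2,4,6-trimethoxyphenyl. The sense of induction of the ferrocenyl diphosphine in steps 2 and 10 is not presumed, so the ligand enantiomer is fixed by a trial run. The benzylic CIP descriptor alternates between R and S along the route only because substituent priorities change; the geometry does not.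

**Step 1**
Reactants: 1 cyclopentanone; 2 2,4,6-trimethoxybenzaldehyde
Product: 4 (E)-2-[(2,4,6-trimethoxyphenyl)methylidene]cyclopentan-1-one, via aldol adduct 3 (not isolated)
Conditions: 1 (5 equiv), NaOH (2 M aq), EtOH, 0 °C → rt
Reagents that add atoms: none
Why: Claisen–Schmidt (crossed aldol) condensation with a non-enolisable aldehyde, in which excess ketone suppresses 2,5-bis-condensation and E1cB dehydration gives the conjugated E-alkene (aryl anti to C=O).

**Step 2**
Reactants: 4 (E)-2-[(2,4,6-trimethoxyphenyl)methylidene]cyclopentan-1-one; 5 isobutylmagnesium bromide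
Product: 7 (2R)-2-methyl-2-[(1R)-3-methyl-1-(2,4,6-trimethoxyphenyl)butyl]cyclopentan-1-one, via bromomagnesium enolate 6 (not isolated)
Conditions: CuBr·SMe2 (5 mol %), Josiphos-type ligand (6 mol %), 5 (1.3 equiv), t-BuOMe, −78 °C; then MeI (5 equiv), DMPU, −78 → 0 °C
Reagents that add atoms: iodomethane, CI
Why: Cu(I)/ferrocenyl-diphosphine-catalysed enantioselective conjugate addition of the Grignard reagent to the s-cis-locked aryl enone sets the benzylic centre under ligand control and gives the tetrasubstituted enolate 6 regiospecifically; its C-methylation (enolate alkylation) should occur anti to the aryl group in the rotamer that keeps the benzylic H in the enolate plane next to O–Mg (A(1,3) strain), which sets the quaternary carbon as R.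

**Step 3**
Reactants: 7 (2R)-2-methyl-2-[(1R)-3-methyl-1-(2,4,6-trimethoxyphenyl)butyl]cyclopentan-1-one
Product: 9 5-[(1R)-3-methyl-1-[(1R)-1-methyl-2-oxocyclopentyl]butyl]-2,4,6-trimethoxybenzene-1,3-dicarbaldehyde, via bis(chloromethoxymethyl)arene 8 (not isolated)
Conditions: Cl2CHOMe (5 equiv), TiCl4 (5 equiv), CH2Cl2, −78 → 0 °C; ice/1 M HCl
Reagents that add atoms: dichloromethyl methyl ether, COC(Cl)Cl; water, O
Why: Rieche formylation at the two free ring positions, each flanked by two methoxy groups, followed by hydrolysis of the α-chloro ethers; it is placed here so that TiCl4 never meets the cyclopropane or the ketal, and the hindered ketone should be a spectator at ≤ 0 °C.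

**Step 4**
Reactants: 9 5-[(1R)-3-methyl-1-[(1R)-1-methyl-2-oxocyclopentyl]butyl]-2,4,6-trimethoxybenzene-1,3-dicarbaldehyde
Product: 10 (2R)-2-[(1R)-1-Ar′-3-methylbutyl]-2-methylcyclopentan-1-one
Conditions: TMSOCH2CH2OTMS (3 equiv), TMSOTf (5 mol %), CH2Cl2, −78 → −30 °C; pyridine quench
Reagents that add atoms: 1,2-bis(trimethylsilyloxy)ethane, C[Si](C)(C)OCCO[Si](C)(C)C
Why: Noyori acetalisation at low temperature is selective for aldehydes over the α-quaternary ketone and masks the formyl groups against hydrazine, the organometallics of step 10 and borane.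

**Step 5**
Reactants: 10 (2R)-2-[(1R)-1-Ar′-3-methylbutyl]-2-methylcyclopentan-1-one
Product: 11 (E)-hydrazone of ketone 10 (NH2 anti to the quaternary carbon; stereocentres unchanged)
Conditions: N2H4·H2O (10 equiv), Et3N, EtOH, reflux
Reagents that add atoms: hydrazine, NN
Why: Hydrazone condensation on the only carbonyl group, with excess hydrazine to suppress azine formation; the acetals are stable to the basic medium.

**Step 6**
Reactants: 11 (E)-hydrazone of ketone 10
Product: 13 (5R)-5-[(1R)-1-Ar′-3-methylbutyl]-1-iodo-5-methylcyclopent-1-ene, via diazoalkane 12 (not isolated)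
Conditions: I2 (2.2 equiv), tetramethylguanidine (6 equiv), THF, 0 °C → rt
Reagents that add atoms: iodine, II
Why: Barton vinyl iodide synthesis, in which oxidation to the diazoalkane, iodination and loss of N2 give an α-iodo cation that can lose a proton only from the CH2 side because the other α-carbon is quaternary; the fully substituted arene cannot be iodinated.

**Step 7**
Reactants: 14 3-methylbut-2-enal
Product: 15 (E)-3-methylbut-2-enal 4-methylbenzenesulfonylhydrazone
Conditions: TsNHNH2 (1.0 equiv), MeOH, rt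
Reagents that add atoms: 4-methylbenzenesulfonohydrazide, Cc1ccc(cc1)S(=O)(=O)NN
Why: Hydrazone condensation at room temperature, which should give the unsaturated tosylhydrazone without cyclisation to a pyrazoline.

**Step 8**
Reactants: 15 (E)-3-methylbut-2-enal 4-methylbenzenesulfonylhydrazone
Product: 18 3,3-dimethylcyclopropene, via tosylhydrazone sodium salt 16 (not isolated), via 1-diazo-3-methylbut-2-ene 17 (not isolated)
Conditions: NaOMe (1.05 equiv), diglyme, 130–150 °C, N2 sweep, product condensed at −78 °C and kept as a cold Et2O solution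
Reagents that add atoms: none
Why: Base-induced tosylhydrazone pyrolysis (Bamford–Stevens conditions, Closs cyclopropene synthesis), in which the salt loses sulfinate, the vinyldiazoalkane loses N2 and the vinylcarbene closes to the cyclopropene, which distils out as it forms.

**Step 9**
Reactants: 19 2-(2-bromoethyl)-2-methyl-1,3-dioxolane
Product: 20 [2-(2-methyl-1,3-dioxolan-2-yl)ethyl]magnesium bromide
Conditions: Mg turnings (I2-activated), THF, 25–30 °C
Reagents that add atoms: magnesium, [Mg]
Why: Grignard formation by magnesium insertion into the primary C–Br bond; the ketal is inert to the reagent at or below 30 °C.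

**Step 10**
Reactants: 20 [2-(2-methyl-1,3-dioxolan-2-yl)ethyl]magnesium bromide; 18 3,3-dimethylcyclopropene; 13 (5R)-5-[(1R)-1-Ar′-3-methylbutyl]-1-iodo-5-methylcyclopent-1-ene
Product: 23 (5R)-5-[(1S)-1-Ar′-3-methylbutyl]-1-{(1S,3R)-2,2-dimethyl-3-[2-(2-methyl-1,3-dioxolan-2-yl)ethyl]cyclopropyl}-5-methylcyclopent-1-ene (cyclopropane substituents cis), via cis-cyclopropylmagnesium bromide 21 (not isolated), via cis-cyclopropylzinc bromide 22 (not isolated)
Conditions: 18 (2.4 equiv), CuI (5 mol %), Josiphos-type ligand (6 mol %), 20 (2.0 equiv, slow addition), Et2O–toluene, −40 → 0 °C, excess 18 purged (Ar); ZnBr2 (2.1 equiv), THF, 0 °C; 13 (1.0 equiv), Pd(OAc)2 (5 mol %), SPhos (10 mol %), 50 °C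
Reagents that add atoms: none
Why: A chiral Cu(I)–alkyl species adds syn across the strained C=C of the C2v-symmetric cyclopropene (strain-release carbocupration, with Cu→Mg exchange turning the catalyst over), so the new C–CH2 bond and the C–Mg bond are cis; the closest known reaction is the copper/ferrocenyl-diphosphine-catalysed enantioselective carbomagnesiation of 3,3-disubstituted cyclopropenes with electrophilic trapping. The cyclopropyl–metal bond is configurationally stable, and Mg→Zn exchange and Negishi coupling (oxidative addition of Pd(0) to the C–I bond of 13, transmetalation, reductive elimination) proceed with retention to form the cyclopropane–cyclopentene bond. No ring is closed: the cyclopropane is brought in intact and only its two exocyclic bonds are made. Both new stereocentres (the carbon bearing the chain and the carbon bearing the cyclopentenyl group) are set in the carbometalation, their absolute sense by the ligand-controlled choice between the two enantiotopic alkene carbons and their cis relation by syn addition plus retention. The step needs enantioselection, which rests on the ligand alone because the symmetric substrate has no regiochemical issue; complete consumption of the alkyl Grignard before zinc and palladium are added, secured by a slight excess of 18 that is purged afterwards; and a bulky biarylphosphine catalyst for the hindered partners, while the stereocentres of 13 are remote and untouched.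

**Step 11**
Reactants: 23 (the cyclopentene from step 10)
Product: 25 (1S,2S,3R)-3-[(1S)-1-Ar′-3-methylbutyl]-2-{(1R,3R)-2,2-dimethyl-3-[2-(2-methyl-1,3-dioxolan-2-yl)ethyl]cyclopropyl}-3-methylcyclopentan-1-ol, via alkylborane 24 (not isolated)
Conditions: BH3·THF (3 equiv), THF, 0 °C → rt; then NaOH (3 M aq), 30 % H2O2, 0 °C → rt
Reagents that add atoms: hydrogen peroxide, OO
Why: Hydroboration–oxidation puts boron on the unsubstituted alkene carbon and hydrogen on the cyclopropyl-bearing carbon (sterics and cyclopropyl-stabilised polarisation agree), syn and from the ring face of the methyl group, with retention in the B→O oxidation; both new centres are provisional, since one is oxidised in step 12 and the other equilibrated in step 13.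

**Step 12**
Reactants: 25 (the cyclopentanol from step 11)
Product: 26 (2S,3R)-3-[(1S)-1-Ar′-3-methylbutyl]-2-{(1R,3R)-2,2-dimethyl-3-[2-(2-methyl-1,3-dioxolan-2-yl)ethyl]cyclopropyl}-3-methylcyclopentan-1-one (cyclopropyl cis to the benzylic arm)
Conditions: TPAP (5 mol %), NMO (1.5 equiv), 4 Å MS, CH2Cl2, rt
Reagents that add atoms: none
Why: Ley–Griffith oxidation of the secondary alcohol under neutral conditions that leave acetals, ketal and cyclopropane untouched.

**Step 13**
Reactants: 26 (the 2S ketone)
Product: 27 (2R,3R)-3-[(1S)-1-Ar′-3-methylbutyl]-2-{(1R,3R)-2,2-dimethyl-3-[2-(2-methyl-1,3-dioxolan-2-yl)ethyl]cyclopropyl}-3-methylcyclopentan-1-one (cyclopropyl cis to the ring methyl)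
Conditions: NaOMe (0.3 equiv), MeOH, 40 °C
Reagents that add atoms: none
Why: Base-mediated epimerisation through the enolate places the cyclopropyl group trans to the bulky benzylic arm, the thermodynamically preferred and natural C2 configuration; the side-chain ketone is still masked, so no intramolecular aldol reaction can occur.

**Step 14**
Reactants: 27 (the 2R ketone)
Product: 28 5-[(1S)-1-[(1R,2R)-2-[(1R,3R)-2,2-dimethyl-3-(3-oxobutyl)cyclopropyl]-1-methyl-3-oxocyclopentyl]-3-methylbutyl]-2,4,6-trimethoxybenzene-1,3-dicarbaldehyde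
Conditions: 1 M HCl–THF (1:4), rt
Reagents that add atoms: water, O
Why: Acid-catalysed acetal hydrolysis removes both aryl dioxolanes and the ketal in one operation; dilute acid at room temperature should not open the unactivated cyclopropane.

**Step 15**
Reactants: 28 (the tri-O-methyl ether)
Product: 29 Macrocarpal N, 5-[(1S)-1-[(1R,2R)-2-[(1R,3R)-2,2-dimethyl-3-(3-oxobutyl)cyclopropyl]-1-methyl-3-oxocyclopentyl]-3-methylbutyl]-2,4,6-trihydroxybenzene-1,3-dicarbaldehyde
Conditions: PhSNa (10 equiv), DMF, 90 °C; then cold 1 M HCl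
Reagents that add atoms: none
Why: Nucleophilic (SN2) O-demethylation by thiolate, where every methoxy group is ortho or para to formyl groups so the aryloxide is a good leaving group; the weakly basic thiolate should spare the ketones and the cyclopropane, which strong Lewis acids would not.

**Compound list**

1 | cyclopentanone | O=C1CCCC1 | starting material
2 | 2,4,6-trimethoxybenzaldehyde | COc1cc(OC)c(C=O)c(OC)c1 | starting material
3 | 2-[hydroxy(2,4,6-trimethoxyphenyl)methyl]cyclopentan-1-one (aldol adduct, diastereomer mixture) | O=C1CCCC1C(O)c1c(OC)cc(OC)cc1OC | intermediate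
4 | (E)-2-[(2,4,6-trimethoxyphenyl)methylidene]cyclopentan-1-one | O=C1CCC/C1=C\c1c(OC)cc(OC)cc1OC | intermediate
5 | isobutylmagnesium bromide | CC(C)C[Mg]Br | starting material
6 | bromomagnesium 2-[(1S)-3-methyl-1-(2,4,6-trimethoxyphenyl)butyl]cyclopent-1-en-1-olate | CC(C)C[C@H](c1c(OC)cc(OC)cc1OC)C1=C(O[Mg]Br)CCC1 | intermediate
7 | (2R)-2-methyl-2-[(1R)-3-methyl-1-(2,4,6-trimethoxyphenyl)butyl]cyclopentan-1-one | O=C1CCC[C@]1(C)[C@H](CC(C)C)c1c(OC)cc(OC)cc1OC | intermediate
8 | bis[chloro(methoxy)methyl] derivative of 7 (both free ring positions; mixture at the CHCl carbons) | O=C1CCC[C@]1(C)[C@H](CC(C)C)c1c(OC)c(C(Cl)OC)c(OC)c(C(Cl)OC)c1OC | intermediate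
9 | 5-[(1R)-3-methyl-1-[(1R)-1-methyl-2-oxocyclopentyl]butyl]-2,4,6-trimethoxybenzene-1,3-dicarbaldehyde | O=C1CCC[C@]1(C)[C@H](CC(C)C)c1c(OC)c(C=O)c(OC)c(C=O)c1OC | intermediate
10 | (2R)-2-{(1R)-1-[3,5-bis(1,3-dioxolan-2-yl)-2,4,6-trimethoxyphenyl]-3-methylbutyl}-2-methylcyclopentan-1-one | O=C1CCC[C@]1(C)[C@H](CC(C)C)c1c(OC)c(C2OCCO2)c(OC)c(C2OCCO2)c1OC | intermediate
11 | (E)-hydrazone of 10 | N/N=C1\CCC[C@]1(C)[C@H](CC(C)C)c1c(OC)c(C2OCCO2)c(OC)c(C2OCCO2)c1OC | intermediate
12 | diazoalkane from 11 (C=N2 in place of C=O of 10) | [N-]=[N+]=C1CCC[C@]1(C)[C@H](CC(C)C)c1c(OC)c(C2OCCO2)c(OC)c(C2OCCO2)c1OC | intermediate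
13 | (5R)-5-{(1R)-1-[3,5-bis(1,3-dioxolan-2-yl)-2,4,6-trimethoxyphenyl]-3-methylbutyl}-1-iodo-5-methylcyclopent-1-ene | IC1=CCC[C@]1(C)[C@H](CC(C)C)c1c(OC)c(C2OCCO2)c(OC)c(C2OCCO2)c1OC | intermediate
14 | 3-methylbut-2-enal | CC(C)=CC=O | starting material
15 | (E)-3-methylbut-2-enal 4-methylbenzenesulfonylhydrazone | CC(C)=C/C=N/NS(=O)(=O)c1ccc(C)cc1 | intermediate
16 | sodium salt of 15 | CC(C)=CC=N[N-]S(=O)(=O)c1ccc(C)cc1.[Na+] | intermediate
17 | 1-diazo-3-methylbut-2-ene | CC(C)=CC=[N+]=[N-] | intermediate
18 | 3,3-dimethylcyclopropene | CC1(C)C=C1 | intermediate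
19 | 2-(2-bromoethyl)-2-methyl-1,3-dioxolane | CC1(CCBr)OCCO1 | starting material
20 | [2-(2-methyl-1,3-dioxolan-2-yl)ethyl]magnesium bromide | CC1(CC[Mg]Br)OCCO1 | intermediate
21 | cis-(1S,3S)-{2,2-dimethyl-3-[2-(2-methyl-1,3-dioxolan-2-yl)ethyl]cyclopropyl}magnesium bromide | CC1(CC[C@@H]2[C@H]([Mg]Br)C2(C)C)OCCO1 | intermediate
22 | cis-(1S,3S)-{2,2-dimethyl-3-[2-(2-methyl-1,3-dioxolan-2-yl)ethyl]cyclopropyl}zinc bromide | CC1(CC[C@@H]2[C@H]([Zn]Br)C2(C)C)OCCO1 | intermediate
23 | (5R)-5-{(1S)-1-[3,5-bis(1,3-dioxolan-2-yl)-2,4,6-trimethoxyphenyl]-3-methylbutyl}-1-{(1S,3R)-2,2-dimethyl-3-[2-(2-methyl-1,3-dioxolan-2-yl)ethyl]cyclopropyl}-5-methylcyclopent-1-ene (cis-cyclopropane) | CC1(CC[C@@H]2[C@H](C3=CCC[C@]3(C)[C@H](CC(C)C)c4c(OC)c(C5OCCO5)c(OC)c(C5OCCO5)c4OC)C2(C)C)OCCO1 | intermediate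
24 | monoalkylborane from 23 (BH2 in place of OH of 25, same configuration) | CC1(CC[C@@H]2[C@H]([C@@H]3[C@@H](B)CC[C@]3(C)[C@H](CC(C)C)c4c(OC)c(C5OCCO5)c(OC)c(C5OCCO5)c4OC)C2(C)C)OCCO1 | intermediate
25 | (1S,2S,3R)-3-[(1S)-1-Ar′-3-methylbutyl]-2-{(1R,3R)-2,2-dimethyl-3-[2-(2-methyl-1,3-dioxolan-2-yl)ethyl]cyclopropyl}-3-methylcyclopentan-1-ol (expected major isomer: OH and ring methyl cis, cyclopropyl trans to both) | CC1(CC[C@@H]2[C@H]([C@@H]3[C@@H](O)CC[C@]3(C)[C@H](CC(C)C)c4c(OC)c(C5OCCO5)c(OC)c(C5OCCO5)c4OC)C2(C)C)OCCO1 | intermediate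
26 | (2S,3R)-3-[(1S)-1-Ar′-3-methylbutyl]-2-{(1R,3R)-2,2-dimethyl-3-[2-(2-methyl-1,3-dioxolan-2-yl)ethyl]cyclopropyl}-3-methylcyclopentan-1-one | CC1(CC[C@@H]2[C@H]([C@@H]3C(=O)CC[C@]3(C)[C@H](CC(C)C)c4c(OC)c(C5OCCO5)c(OC)c(C5OCCO5)c4OC)C2(C)C)OCCO1 | intermediate
27 | (2R,3R)-3-[(1S)-1-Ar′-3-methylbutyl]-2-{(1R,3R)-2,2-dimethyl-3-[2-(2-methyl-1,3-dioxolan-2-yl)ethyl]cyclopropyl}-3-methylcyclopentan-1-one | CC1(CC[C@@H]2[C@H]([C@H]3C(=O)CC[C@]3(C)[C@H](CC(C)C)c4c(OC)c(C5OCCO5)c(OC)c(C5OCCO5)c4OC)C2(C)C)OCCO1 | intermediate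
28 | 5-[(1S)-1-[(1R,2R)-2-[(1R,3R)-2,2-dimethyl-3-(3-oxobutyl)cyclopropyl]-1-methyl-3-oxocyclopentyl]-3-methylbutyl]-2,4,6-trimethoxybenzene-1,3-dicarbaldehyde | CC(=O)CC[C@@H]1[C@H]([C@H]2C(=O)CC[C@]2(C)[C@H](CC(C)C)c2c(OC)c(C=O)c(OC)c(C=O)c2OC)C1(C)C | intermediate
29 | Macrocarpal N | CC(=O)CC[C@@H]1[C@H]([C@H]2C(=O)CC[C@]2(C)[C@H](CC(C)C)c2c(O)c(C=O)c(O)c(C=O)c2O)C1(C)C | target

**Step count and risks**

Total steps: 15. Longest linear sequence: 12 (steps 1–6 and 10–15, from cyclopentanone).

Steps most likely to fail: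

1. Step 2. Conjugate addition may stall or turn into 1,2-addition at a β-carbon shielded by the twisted 2,6-dimethoxyaryl ring, the ligand may give poor enantioface selection, and the methylation may show poor facial selectivity or O-alkylation. The fallback replaces asymmetric catalysis by chirality transfer. It sets out from 4: Corey–Bakshi–Shibata reduction should give (1R,E)-2-[(2,4,6-trimethoxyphenyl)methylidene]cyclopentan-1-ol F1, and esterification with picolinic acid (DCC, DMAP) gives its pyridine-2-carboxylate F2. CuBr·SMe2-mediated anti-SN2′ substitution of F2 with 5 transfers the carbinol chirality to the benzylic carbon and gives 1-[(1S)-3-methyl-1-(2,4,6-trimethoxyphenyl)butyl]cyclopent-1-ene F3. Hydroboration–oxidation gives trans-2-[(1S)-3-methyl-1-(2,4,6-trimethoxyphenyl)butyl]cyclopentan-1-ol F4, and TPAP/NMO oxidation gives 2-[(1S)-3-methyl-1-(2,4,6-trimethoxyphenyl)butyl]cyclopentan-1-one F5. Methylation of its more substituted enolate (thermodynamic silyl enol ether, MeLi, then MeI) under the same allylic-strain control comes back to the route at 7.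

2. Step 10. Transmetalation and reductive elimination at the hindered cis-trisubstituted cyclopropylzinc may be slow, so that protodemetalation or coupling of residual alkylzinc takes over, and enantioface selection on the symmetric cyclopropene may be incomplete with no chance to upgrade it in the one-pot mode. The fallback uses an isolated boron nucleophile. It sets out from 21, generated from 20 and 18 as in step 10, which is quenched with 2-isopropoxy-4,4,5,5-tetramethyl-1,3,2-dioxaborolane to give cis-2-{2,2-dimethyl-3-[2-(2-methyl-1,3-dioxolan-2-yl)ethyl]cyclopropyl}-4,4,5,5-tetramethyl-1,3,2-dioxaborolane F6; this can be purified and assayed. Suzuki–Miyaura coupling of F6 with 13 (Pd(OAc)2, dialkylbiarylphosphine, K3PO4, toluene–water, 90 °C) proceeds with retention and comes back to the route at 23.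

3. Step 15. With both ketones free, the hot basic medium may trigger an intramolecular aldol reaction between the methyl ketone and the cyclopentanone, and the last demethylation of the phenoxide may stall. The fallback keeps the methyl ketone masked during demethylation. It sets out from 27: brief treatment with PPTS in wet acetone should hydrolyse only the two very electron-rich aryl dioxolanes and give 5-[(1S)-1-[(1R,2R)-2-{(1R,3R)-2,2-dimethyl-3-[2-(2-methyl-1,3-dioxolan-2-yl)ethyl]cyclopropyl}-1-methyl-3-oxocyclopentyl]-3-methylbutyl]-2,4,6-trimethoxybenzene-1,3-dicarbaldehyde F7. Thiolate demethylation (PhSNa, DMF) then gives the corresponding 2,4,6-trihydroxy ketal F8, and mild aqueous acid removes the ketal last, arriving at 29.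

**Further compounds**

F1 | step 2 | (1R,E)-2-[(2,4,6-trimethoxyphenyl)methylidene]cyclopentan-1-ol | O[C@@H]1CCC/C1=C\c1c(OC)cc(OC)cc1OC
F2 | step 2 | (1R,E)-2-[(2,4,6-trimethoxyphenyl)methylidene]cyclopentyl pyridine-2-carboxylate | O=C(O[C@@H]1CCC/C1=C\c1c(OC)cc(OC)cc1OC)c1ccccn1
F3 | step 2 | 1-[(1S)-3-methyl-1-(2,4,6-trimethoxyphenyl)butyl]cyclopent-1-ene | CC(C)C[C@H](c1c(OC)cc(OC)cc1OC)C1=CCCC1
F4 | step 2 | trans-2-[(1S)-3-methyl-1-(2,4,6-trimethoxyphenyl)butyl]cyclopentan-1-ol (ring centres as a diastereomer mixture) | CC(C)C[C@H](c1c(OC)cc(OC)cc1OC)C1CCCC1O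
F5 | step 2 | 2-[(1S)-3-methyl-1-(2,4,6-trimethoxyphenyl)butyl]cyclopentan-1-one (C2 epimers) | CC(C)C[C@H](c1c(OC)cc(OC)cc1OC)C1CCCC1=O
F6 | step 10 | cis-2-{2,2-dimethyl-3-[2-(2-methyl-1,3-dioxolan-2-yl)ethyl]cyclopropyl}-4,4,5,5-tetramethyl-1,3,2-dioxaborolane | CC1(CC[C@@H]2[C@H](B3OC(C)(C)C(C)(C)O3)C2(C)C)OCCO1
F7 | step 15 | 5-[(1S)-1-[(1R,2R)-2-{(1R,3R)-2,2-dimethyl-3-[2-(2-methyl-1,3-dioxolan-2-yl)ethyl]cyclopropyl}-1-methyl-3-oxocyclopentyl]-3-methylbutyl]-2,4,6-trimethoxybenzene-1,3-dicarbaldehyde | CC1(CC[C@@H]2[C@H]([C@H]3C(=O)CC[C@]3(C)[C@H](CC(C)C)c4c(OC)c(C=O)c(OC)c(C=O)c4OC)C2(C)C)OCCO1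
F8 | step 15 | 5-[(1S)-1-[(1R,2R)-2-{(1R,3R)-2,2-dimethyl-3-[2-(2-methyl-1,3-dioxolan-2-yl)ethyl]cyclopropyl}-1-methyl-3-oxocyclopentyl]-3-methylbutyl]-2,4,6-trihydroxybenzene-1,3-dicarbaldehyde | CC1(CC[C@@H]2[C@H]([C@H]3C(=O)CC[C@]3(C)[C@H](CC(C)C)c4c(O)c(C=O)c(O)c(C=O)c4O)C2(C)C)OCCO1
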